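**Plan**

1. Cuts (halimane numbering): the O14 acetyl group; the C13–O and C14–O bonds (from an (E)-13-en-15-ol); C9–C11 (side chain); C9–C10 (ring B); then ring A through C3–C4 and C5–C10.
2. Enabling feature: in ring A the sp2 carbon C1 lies para to the quaternary, carboxyl-bearing C4, and the C4 methyl is cis to the C5–C6 bond. With C1 carried as a ketone, ring A is the para adduct of a 2-silyloxybutadiene (C10–C1–C2–C3) and an (E)-α-methyl enal (C4=C5, C18 as CHO).
3. Forward order: ring A by an enantioselective [4+2] that is completed by C3–C4 bond formation; ring B by C9–C10 aldol condensation onto the C1 ketone; conjugate addition of the whole side chain to C9; removal of the C1 oxygen through its enol triflate, which leaves C1=C10; side-chain epoxidation, hydrolysis and acetylation last.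
4. Stereochemistry: C4/C5 absolute from the oxazaborolidinium catalyst, relative from the (E)-enal; C8 from (R)-β-citronellene, held by the thermodynamic preference of the bicyclic enone; C9 by addition anti to the C8 methyl; C13/C14 by Sharpless epoxidation and inversion at C13 on hydrolysis.

Key step: step 3

Remark on numbering: C1–C10 are the decalin carbons, C11–C15 the side chain, C16 the methyl on C13, C17 the methyl on C8, C18 the carboxyl carbon on C4, C19 the methyl on C4, C20 the methyl on C9.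

Assumption: enal 3 is taken to bind the protonated oxazaborolidine in the formyl C–H···O mode of α-substituted acroleins, for which the (R)-catalyst should give the (4S,5S) adduct; if the sense proves opposite, the (S)-catalyst is used with nothing else changed.

**Route**

Step 1
Reactants: 1 (R)-3,7-dimethylocta-1,6-diene ((R)-β-citronellene)
Product: 3 (R,E)-2,6-dimethylocta-2,7-dienal, via allylic alcohol 2 (not isolated)
Conditions: SeO2 (0.5 equiv), t-BuOOH, salicylic acid (cat.), CH2Cl2, rt; then MnO2, CH2Cl2, rt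
Reagents that add atoms: tert-butyl hydroperoxide, CC(C)(C)OO (oxygen atom, relayed through selenium dioxide, O=[Se]=O)
Why: Allylic oxidation with SeO2 (ene reaction, then [2,3]-sigmatropic shift) should pick the (E)-methyl of the electron-rich trisubstituted alkene over the vinyl group, and MnO2 oxidation of the allylic alcohol completes the (E)-enal without touching the C8 stereocentre.

Step 2
Reactants: 4 but-3-en-2-one (methyl vinyl ketone)
Product: 5 2-(triisopropylsilyloxy)buta-1,3-diene
Conditions: TIPSOTf, Et3N, Et2O, 0 °C to rt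
Reagents that add atoms: triisopropylsilyl trifluoromethanesulfonate, CC(C)[Si](OS(=O)(=O)C(F)(F)F)(C(C)C)C(C)C
Why: Soft enolisation of the enone with a silyl triflate and an amine base (silyl dienol ether formation) gives the cross-conjugated 2-silyloxydiene.

Step 3
Reactants: 3 (R,E)-2,6-dimethylocta-2,7-dienal; 5 2-(triisopropylsilyloxy)buta-1,3-diene
Product: 7 (1S,2S)-1-methyl-2-[(3R)-3-methylpent-4-en-1-yl]-4-oxocyclohexane-1-carbaldehyde, via silyl enol ether cycloadduct 6 (not isolated)
Conditions: (R)-1-(2-methylphenyl)-3,3-diphenyltetrahydro-1H,3H-pyrrolo[1,2-c][1,3,2]oxazaborole (20 mol %), HNTf2 (18 mol %), CH2Cl2, −40 to −20 °C; then aq. HF, MeCN, 0 °C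
Reagents that add atoms: none
Why: The protonated oxazaborolidine binds the formyl group of 3 (B–O coordination, formyl C–H···O contact, s-trans enal) and lowers its LUMO, so the 2-silyloxydiene should add in an asynchronous [4+2] cycloaddition in which the C5–C10 bond (enal β-carbon to the CH2 terminus next to the silyloxy carbon) leads and ring A is closed by the C3–C4 bond at the enal α-carbon; HF then cleaves the silyl enol ether 6 to the C1 ketone. The closest known reaction type is the cationic oxazaborolidine-catalysed Diels–Alder reaction of 2-(trialkylsilyloxy)butadienes with α-substituted acroleins. Ring A closes in a suprafacial [4π+2π] mode (in the stepwise limit a Mukaiyama–Michael addition followed by a 6-(enolexo)-endo-trig closure through C3–C4). C4 and C5 are set together: the relative configuration (C19 methyl cis to C6, formyl cis to H5) follows from the (E)-geometry of 3, and the absolute configuration from the catalyst, whose phenyl group shields one face of the bound enal. The step needs para regioselectivity (C1 oxygen para to C4), which the donor at C1 of the diene and the formyl-polarised dienophile secure, and C=C over C=O chemoselectivity, which the α-substituted enal bound to this catalyst secures; the isolated vinyl group and C8 take no part.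

Step 4
Reactants: 7 (1S,2S)-1-methyl-2-[(3R)-3-methylpent-4-en-1-yl]-4-oxocyclohexane-1-carbaldehyde
Product: 8 (1S,2S)-1-methyl-2-[(3R)-3-methylpent-4-en-1-yl]-4-oxocyclohexane-1-carboxylic acid
Conditions: NaClO2, NaH2PO4, 2-methylbut-2-ene, t-BuOH/H2O, rt
Reagents that add atoms: sodium chlorite, [Na+].[O-]Cl=O
Why: Pinnick oxidation converts the hindered, non-enolisable aldehyde into the acid without affecting the ketone, and the alkene scavenger protects the vinyl group from HOCl.

Step 5
Reactants: 8 (1S,2S)-1-methyl-2-[(3R)-3-methylpent-4-en-1-yl]-4-oxocyclohexane-1-carboxylic acid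
Product: 9 benzyl (1S,2S)-1-methyl-2-[(3R)-3-methylpent-4-en-1-yl]-4-oxocyclohexane-1-carboxylate
Conditions: BnBr, Cs2CO3, DMF, rt
Reagents that add atoms: benzyl bromide, BrCc1ccccc1
Why: SN2 O-alkylation of the caesium carboxylate is insensitive to the hindrance at quaternary C4 and gives an ester that should survive the organometallic, acidic and palladium–formate steps and is removed later by hydrogenolysis.

Step 6
Reactants: 9 benzyl (1S,2S)-1-methyl-2-[(3R)-3-methylpent-4-en-1-yl]-4-oxocyclohexane-1-carboxylate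
Product: 10 benzyl (1S,2S)-1-methyl-2-[(3R)-3-methyl-4-oxopentyl]-4-oxocyclohexane-1-carboxylate
Conditions: PdCl2 (10 mol %), CuCl, O2 (1 atm), DMF/H2O, rt
Reagents that add atoms: water, O
Why: Wacker oxidation of the monosubstituted alkene (Markovnikov hydroxypalladation) should give the methyl ketone, which supplies C9 as a carbonyl carbon carrying the C20 methyl.

Step 7
Reactants: 10 benzyl (1S,2S)-1-methyl-2-[(3R)-3-methyl-4-oxopentyl]-4-oxocyclohexane-1-carboxylate
Product: 12 benzyl (1S,6R,8aS)-1,5,6-trimethyl-4-oxo-1,2,3,4,6,7,8,8a-octahydronaphthalene-1-carboxylate, via aldol adduct 11 (not isolated)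
Conditions: p-TsOH·H2O (10 mol %), toluene, reflux, azeotropic removal of water
Reagents that add atoms: none
Why: Acid-catalysed intramolecular aldol condensation joins C10 (enol of the C1 ketone) to the C9 carbonyl in the only six-membered mode that can dehydrate into conjugation; C4 and C5 cannot epimerise, whereas C8 equilibrates through the enol and dienol and should settle with its methyl pseudo-axial and anti to H5, which avoids A(1,2) strain with the C20 methyl (the minor C8 epimer can be re-equilibrated).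

Step 8
Reactants: 13 4-bromobut-1-yne
Product: 15 (E)-5-bromo-3-methylpent-2-en-1-ol, via alkenylalane 14 (not isolated)
Conditions: Me3Al, Cp2ZrCl2 (20 mol %), CH2Cl2, 0 °C to rt; then (CH2O)n, THF, 0 °C to rt; aq. HCl
Reagents that add atoms: trimethylaluminium, C[Al](C)C; paraformaldehyde (as formaldehyde), C=O
Why: Zirconium-catalysed carboalumination adds methyl and aluminium syn across the terminal alkyne (methyl to the internal carbon), and hydroxymethylation of the alkenylalane with retention gives the (E)-trisubstituted allylic alcohol.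

Step 9
Reactants: 15 (E)-5-bromo-3-methylpent-2-en-1-ol
Product: 16 (E)-[(5-bromo-3-methylpent-2-en-1-yl)oxy](tert-butyl)dimethylsilane
Conditions: TBSCl, imidazole, DMF, rt
Reagents that add atoms: tert-butyldimethylsilyl chloride, CC(C)(C)[Si](C)(C)Cl
Why: Silylation of the primary allylic alcohol masks the hydroxyl so that the Grignard reagent can be formed.

Step 10
Reactants: 12 benzyl (1S,6R,8aS)-1,5,6-trimethyl-4-oxo-1,2,3,4,6,7,8,8a-octahydronaphthalene-1-carboxylate; 16 (E)-[(5-bromo-3-methylpent-2-en-1-yl)oxy](tert-butyl)dimethylsilane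
Product: 19 benzyl (1S,5S,6R,8aS)-5-[(E)-5-(tert-butyldimethylsilyloxy)-3-methylpent-3-en-1-yl]-1,5,6-trimethyl-4-(trifluoromethylsulfonyloxy)-1,2,3,5,6,7,8,8a-octahydronaphthalene-1-carboxylate, via Grignard reagent 17 (not isolated), via magnesium enolate 18 (not isolated)
Conditions: 16, Mg, THF, rt; CuBr·SMe2 (30 mol %), then 12, THF, −40 to 0 °C; then N-(5-chloropyridin-2-yl)bis(trifluoromethanesulfonyl)imide, −78 °C to rt
Reagents that add atoms: N-(5-chloropyridin-2-yl)bis(trifluoromethanesulfonyl)imide, FC(F)(F)S(=O)(=O)N(c1ccc(Cl)cn1)S(=O)(=O)C(F)(F)F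
Why: Copper-catalysed conjugate addition of the primary Grignard reagent to the s-cis tetrasubstituted enone (as with pulegone-type enones) should occur at C9 anti to the pseudo-axial C8 methyl (trans-diaxial addition), which places C11 cis to H5 and the C20 methyl cis to the C17 methyl, and the regiodefined C1(O)=C10 magnesium enolate is trapped on oxygen as the enol triflate.

Step 11
Reactants: 19 benzyl (1S,5S,6R,8aS)-5-[(E)-5-(tert-butyldimethylsilyloxy)-3-methylpent-3-en-1-yl]-1,5,6-trimethyl-4-(trifluoromethylsulfonyloxy)-1,2,3,5,6,7,8,8a-octahydronaphthalene-1-carboxylate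
Product: 20 benzyl (1S,5S,6R,8aS)-5-[(E)-5-(tert-butyldimethylsilyloxy)-3-methylpent-3-en-1-yl]-1,5,6-trimethyl-1,2,3,5,6,7,8,8a-octahydronaphthalene-1-carboxylate
Conditions: Pd(OAc)2 (5 mol %), PPh3, HCO2H, Bu3N, DMF, 60 °C
Reagents that add atoms: none
Why: Palladium-catalysed formate reduction of the enol triflate (oxidative addition, formate exchange, decarboxylation, reductive elimination) replaces the triflate by hydrogen and so removes the C1 oxygen with the double bond fixed at C1=C10.

Step 12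
Reactants: 20 benzyl (1S,5S,6R,8aS)-5-[(E)-5-(tert-butyldimethylsilyloxy)-3-methylpent-3-en-1-yl]-1,5,6-trimethyl-1,2,3,5,6,7,8,8a-octahydronaphthalene-1-carboxylate
Product: 21 benzyl (1S,5S,6R,8aS)-5-[(E)-5-hydroxy-3-methylpent-3-en-1-yl]-1,5,6-trimethyl-1,2,3,5,6,7,8,8a-octahydronaphthalene-1-carboxylate
Conditions: TBAF, THF, 0 °C to rt
Reagents that add atoms: none
Why: Fluoride cleaves the silyl ether and frees the allylic hydroxyl that directs the next step, while the hindered benzyl ester is inert.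

Step 13
Reactants: 21 benzyl (1S,5S,6R,8aS)-5-[(E)-5-hydroxy-3-methylpent-3-en-1-yl]-1,5,6-trimethyl-1,2,3,5,6,7,8,8a-octahydronaphthalene-1-carboxylate
Product: 22 benzyl (1S,5S,6R,8aS)-5-{2-[(2R,3R)-3-(hydroxymethyl)-2-methyloxiran-2-yl]ethyl}-1,5,6-trimethyl-1,2,3,5,6,7,8,8a-octahydronaphthalene-1-carboxylate
Conditions: Ti(OiPr)4 (10 mol %), D-(−)-diethyl tartrate (12 mol %), t-BuOOH, 4 Å molecular sieves, CH2Cl2, −20 °C
Reagents that add atoms: tert-butyl hydroperoxide, CC(C)(C)OO
Why: Sharpless asymmetric epoxidation is directed by the allylic hydroxyl, so only the side-chain alkene reacts, and D-(−)-diethyl tartrate should deliver oxygen to the face that gives the (13R,14R)-epoxide under reagent control.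

Step 14
Reactants: 22 benzyl (1S,5S,6R,8aS)-5-{2-[(2R,3R)-3-(hydroxymethyl)-2-methyloxiran-2-yl]ethyl}-1,5,6-trimethyl-1,2,3,5,6,7,8,8a-octahydronaphthalene-1-carboxylate
Product: 23 benzyl (1S,5S,6R,8aS)-1,5,6-trimethyl-5-[(3S,4R)-3,4,5-trihydroxy-3-methylpentyl]-1,2,3,5,6,7,8,8a-octahydronaphthalene-1-carboxylate
Conditions: HClO4 (5 mol %), THF/H2O, 0 °C to rt
Reagents that add atoms: water, O
Why: Acid-catalysed hydrolysis of the 2,3-epoxy alcohol should open the epoxide at the tertiary C13 (Markovnikov, borderline SN2) with inversion, which gives the (13S,14R)-triol while C14 keeps its configuration.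

Step 15
Reactants: 23 benzyl (1S,5S,6R,8aS)-1,5,6-trimethyl-5-[(3S,4R)-3,4,5-trihydroxy-3-methylpentyl]-1,2,3,5,6,7,8,8a-octahydronaphthalene-1-carboxylate
Product: 24 (1S,5S,6R,8aS)-1,5,6-trimethyl-5-[(3S,4R)-3,4,5-trihydroxy-3-methylpentyl]-1,2,3,5,6,7,8,8a-octahydronaphthalene-1-carboxylic acid
Conditions: H2 (1 atm), Pd/C, EtOAc, rt
Reagents that add atoms: none
Why: Hydrogenolysis cleaves the benzyl ester under neutral conditions, and the hindered trisubstituted C1=C10 alkene next to quaternary C9 should be reduced much more slowly.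

Step 16
Reactants: 24 (1S,5S,6R,8aS)-1,5,6-trimethyl-5-[(3S,4R)-3,4,5-trihydroxy-3-methylpentyl]-1,2,3,5,6,7,8,8a-octahydronaphthalene-1-carboxylic acid
Product: 26 CNP0164901.1 (1S,5S,6R,8aS)-5-[(3S,4R)-4-acetoxy-3,5-dihydroxy-3-methylpentyl]-1,5,6-trimethyl-1,2,3,5,6,7,8,8a-octahydronaphthalene-1-carboxylic acid, via cyclic orthoester 25 (not isolated)
Conditions: MeC(OMe)3, PPTS (cat.), CH2Cl2, rt; then AcOH/H2O (4:1), rt
Reagents that add atoms: trimethyl orthoacetate, COC(C)(OC)OC
Why: Acid-catalysed orthoester exchange ties the 14,15-diol into a 2-methoxy-2-methyl-1,3-dioxolane, whose mild aqueous acid hydrolysis should collapse mainly to the secondary C14 acetate with O15 free (orthoester-mediated monoacylation); the tertiary C13 hydroxyl and the hindered acid stay out, and no base is present to drive acyl migration.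

**Compound list**

1 | (R)-3,7-dimethylocta-1,6-diene ((R)-β-citronellene) | C=C[C@H](C)CCC=C(C)C | starting material
2 | (R,E)-2,6-dimethylocta-2,7-dien-1-ol | C=C[C@H](C)CC/C=C(\C)CO | intermediate
3 | (R,E)-2,6-dimethylocta-2,7-dienal | C=C[C@H](C)CC/C=C(\C)C=O | intermediate
4 | but-3-en-2-one (methyl vinyl ketone) | CC(=O)C=C | starting material
5 | 2-(triisopropylsilyloxy)buta-1,3-diene | C=CC(=C)O[Si](C(C)C)(C(C)C)C(C)C | intermediate
6 | (1S,6S)-1-methyl-6-[(3R)-3-methylpent-4-en-1-yl]-4-(triisopropylsilyloxy)cyclohex-3-ene-1-carbaldehyde | O=C[C@@]1(C)CC=C(O[Si](C(C)C)(C(C)C)C(C)C)C[C@@H]1CC[C@@H](C)C=C | intermediate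
7 | (1S,2S)-1-methyl-2-[(3R)-3-methylpent-4-en-1-yl]-4-oxocyclohexane-1-carbaldehyde | O=C[C@@]1(C)CCC(=O)C[C@@H]1CC[C@@H](C)C=C | intermediate
8 | (1S,2S)-1-methyl-2-[(3R)-3-methylpent-4-en-1-yl]-4-oxocyclohexane-1-carboxylic acid | OC(=O)[C@@]1(C)CCC(=O)C[C@@H]1CC[C@@H](C)C=C | intermediate
9 | benzyl (1S,2S)-1-methyl-2-[(3R)-3-methylpent-4-en-1-yl]-4-oxocyclohexane-1-carboxylate | O=C(OCc2ccccc2)[C@@]1(C)CCC(=O)C[C@@H]1CC[C@@H](C)C=C | intermediate
10 | benzyl (1S,2S)-1-methyl-2-[(3R)-3-methyl-4-oxopentyl]-4-oxocyclohexane-1-carboxylate | O=C(OCc2ccccc2)[C@@]1(C)CCC(=O)C[C@@H]1CC[C@@H](C)C(C)=O | intermediate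
11 | benzyl (1S,6R,8aS)-5-hydroxy-1,5,6-trimethyl-4-oxodecahydronaphthalene-1-carboxylate (aldol adduct, mixture at C4a and C5) | O=C(OCc3ccccc3)[C@@]1(C)CCC(=O)C2C(C)(O)[C@H](C)CC[C@H]12 | intermediate
12 | benzyl (1S,6R,8aS)-1,5,6-trimethyl-4-oxo-1,2,3,4,6,7,8,8a-octahydronaphthalene-1-carboxylate | O=C(OCc3ccccc3)[C@@]1(C)CCC(=O)C2=C(C)[C@H](C)CC[C@H]12 | intermediate
13 | 4-bromobut-1-yne | C#CCCBr | starting material
14 | (E)-(4-bromo-2-methylbut-1-en-1-yl)dimethylalane | C[Al](C)/C=C(C)/CCBr | intermediate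
15 | (E)-5-bromo-3-methylpent-2-en-1-ol | OC/C=C(C)/CCBr | intermediate
16 | (E)-[(5-bromo-3-methylpent-2-en-1-yl)oxy](tert-butyl)dimethylsilane | CC(C)(C)[Si](C)(C)OC/C=C(C)/CCBr | intermediate
17 | (E)-[5-(tert-butyldimethylsilyloxy)-3-methylpent-3-en-1-yl]magnesium bromide | CC(C)(C)[Si](C)(C)OC/C=C(C)/CC[Mg]Br | intermediate
18 | bromomagnesium C1(O)=C10 enolate of the C9 adduct (benzyl ester, silyl ether) | CC(C)(C)[Si](C)(C)OC/C=C(C)/CC[C@]1(C)C2=C(O[Mg]Br)CC[C@](C)(C(=O)OCc3ccccc3)[C@H]2CC[C@H]1C | intermediate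
19 | benzyl (1S,5S,6R,8aS)-5-[(E)-5-(tert-butyldimethylsilyloxy)-3-methylpent-3-en-1-yl]-1,5,6-trimethyl-4-(trifluoromethylsulfonyloxy)-1,2,3,5,6,7,8,8a-octahydronaphthalene-1-carboxylate | CC(C)(C)[Si](C)(C)OC/C=C(C)/CC[C@]1(C)C2=C(OS(=O)(=O)C(F)(F)F)CC[C@](C)(C(=O)OCc3ccccc3)[C@H]2CC[C@H]1C | intermediate
20 | benzyl (1S,5S,6R,8aS)-5-[(E)-5-(tert-butyldimethylsilyloxy)-3-methylpent-3-en-1-yl]-1,5,6-trimethyl-1,2,3,5,6,7,8,8a-octahydronaphthalene-1-carboxylate | CC(C)(C)[Si](C)(C)OC/C=C(C)/CC[C@]1(C)C2=CCC[C@](C)(C(=O)OCc3ccccc3)[C@H]2CC[C@H]1C | intermediate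
21 | benzyl (1S,5S,6R,8aS)-5-[(E)-5-hydroxy-3-methylpent-3-en-1-yl]-1,5,6-trimethyl-1,2,3,5,6,7,8,8a-octahydronaphthalene-1-carboxylate | OC/C=C(C)/CC[C@]1(C)C2=CCC[C@](C)(C(=O)OCc3ccccc3)[C@H]2CC[C@H]1C | intermediate
22 | benzyl (1S,5S,6R,8aS)-5-{2-[(2R,3R)-3-(hydroxymethyl)-2-methyloxiran-2-yl]ethyl}-1,5,6-trimethyl-1,2,3,5,6,7,8,8a-octahydronaphthalene-1-carboxylate | OC[C@H]1O[C@]1(C)CC[C@]2(C)C3=CCC[C@](C)(C(=O)OCc4ccccc4)[C@H]3CC[C@H]2C | intermediate
23 | benzyl (1S,5S,6R,8aS)-1,5,6-trimethyl-5-[(3S,4R)-3,4,5-trihydroxy-3-methylpentyl]-1,2,3,5,6,7,8,8a-octahydronaphthalene-1-carboxylate | O[C@H](CO)[C@@](C)(O)CC[C@]1(C)C2=CCC[C@](C)(C(=O)OCc3ccccc3)[C@H]2CC[C@H]1C | intermediate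
24 | (1S,5S,6R,8aS)-1,5,6-trimethyl-5-[(3S,4R)-3,4,5-trihydroxy-3-methylpentyl]-1,2,3,5,6,7,8,8a-octahydronaphthalene-1-carboxylic acid | O[C@H](CO)[C@@](C)(O)CC[C@]1(C)C2=CCC[C@](C)(C(=O)O)[C@H]2CC[C@H]1C | intermediate
25 | 14,15-O-(1-methoxyethylidene) cyclic orthoester of 24 (mixture at the orthoester carbon) | COC1(C)OC[C@@H](O1)[C@@](C)(O)CC[C@]2(C)C3=CCC[C@](C)(C(=O)O)[C@H]3CC[C@H]2C | intermediate
26 | CNP0164901.1, (1S,5S,6R,8aS)-5-[(3S,4R)-4-acetoxy-3,5-dihydroxy-3-methylpentyl]-1,5,6-trimethyl-1,2,3,5,6,7,8,8a-octahydronaphthalene-1-carboxylic acid | CC(=O)O[C@H](CO)[C@@](C)(O)CC[C@]1(C)C2=CCC[C@](C)(C(=O)O)[C@H]2CC[C@H]1C | target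

**Count and risks**

Total steps: 16. Longest linear sequence: 13 steps (steps 1, 3–7 and 10–16); steps 2, 8 and 9 are convergent branches.

Step 10 is the most likely to fail. The cuprate may not add to the fully substituted C9 (1,2-addition to the C1 carbonyl or simple enolisation instead), or it may discriminate the two faces poorly. The fallback sets out from 12 and returns at 21. A smaller sp2 nucleophile (vinylmagnesium bromide, CuBr·SMe2, THF, then the same pyridyl triflimide) would give the 9-vinyl enol triflate F1, and the Pd(OAc)2/PPh3/HCO2H/Bu3N reduction would give the 9-vinyl alkene F2. Hydroboration with 9-BBN-H, which should touch only the monosubstituted vinyl group, would give the B-alkyl-9-borabicyclononane F3. A B-alkyl Suzuki–Miyaura coupling (PdCl2(dppf), K3PO4, DMF/H2O) with ethyl (E)-3-(trifluoromethylsulfonyloxy)but-2-enoate F4 (from ethyl acetoacetate, Tf2O and aqueous Me4NOH) would give the (E)-enoate F5. DIBAL-H at −78 °C should reduce the unhindered conjugated ethyl ester and not the hindered benzyl ester, giving allylic alcohol 21.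

Step 3 is the second risk. The β-substituted α-methyl enal may react too slowly with the acyclic diene, the silyl enol ether may add to the carbonyl group instead, or enantiofacial discrimination may be insufficient. The fallback sets out from 3 and 5 and returns at 8. The cycloaddition would be run with the achiral Lewis acid Me2AlCl (CH2Cl2, −78 °C), giving up catalyst control. Because 3 is a single enantiomer at C8, the two facial outcomes are diastereomers: 6 and the (1R,6R)-silyl enol ether F6. HF cleavage would give 7 and the (1R,2R)-keto aldehyde F7, and oxidation as in step 4 would give 8 and the (1R,2R)-acid F8. The acids would be separated by crystallisation or chromatography, and 8 continues at step 5.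

Step 16 is the third risk. The hemi-orthoester may collapse to the primary acetate, or the acetyl group may migrate from O14 to O15 during work-up. The fallback sets out from 24 and returns at 26. Both hydroxyls would be acetylated (Ac2O, pyridine, DMAP, then aqueous work-up) to give the 14,15-diacetate F9. The primary acetate would then be removed selectively with immobilised Candida antarctica lipase B (phosphate buffer pH 7, MTBE), which should leave the hindered secondary acetate and give 26.

**Further compounds**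

F1 | step 10 | benzyl (1S,5S,6R,8aS)-5-ethenyl-1,5,6-trimethyl-4-(trifluoromethylsulfonyloxy)-1,2,3,5,6,7,8,8a-octahydronaphthalene-1-carboxylate | C=C[C@]1(C)C2=C(OS(=O)(=O)C(F)(F)F)CC[C@](C)(C(=O)OCc3ccccc3)[C@H]2CC[C@H]1C
F2 | step 10 | benzyl (1S,5S,6R,8aS)-5-ethenyl-1,5,6-trimethyl-1,2,3,5,6,7,8,8a-octahydronaphthalene-1-carboxylate | C=C[C@]1(C)C2=CCC[C@](C)(C(=O)OCc3ccccc3)[C@H]2CC[C@H]1C
F3 | step 10 | benzyl (1S,5S,6R,8aS)-5-[2-(9-borabicyclo[3.3.1]nonan-9-yl)ethyl]-1,5,6-trimethyl-1,2,3,5,6,7,8,8a-octahydronaphthalene-1-carboxylate | C1CC2CCCC(C1)B2CC[C@]3(C)C4=CCC[C@](C)(C(=O)OCc5ccccc5)[C@H]4CC[C@H]3C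
F4 | step 10 | ethyl (E)-3-(trifluoromethylsulfonyloxy)but-2-enoate | CCOC(=O)/C=C(\C)OS(=O)(=O)C(F)(F)F
F5 | step 10 | benzyl (1S,5S,6R,8aS)-5-[(E)-5-ethoxy-3-methyl-5-oxopent-3-en-1-yl]-1,5,6-trimethyl-1,2,3,5,6,7,8,8a-octahydronaphthalene-1-carboxylate | CCOC(=O)/C=C(\C)CC[C@]1(C)C2=CCC[C@](C)(C(=O)OCc3ccccc3)[C@H]2CC[C@H]1C
F6 | step 3 | (1R,6R)-1-methyl-6-[(3R)-3-methylpent-4-en-1-yl]-4-(triisopropylsilyloxy)cyclohex-3-ene-1-carbaldehyde | O=C[C@]1(C)CC=C(O[Si](C(C)C)(C(C)C)C(C)C)C[C@H]1CC[C@@H](C)C=C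
F7 | step 3 | (1R,2R)-1-methyl-2-[(3R)-3-methylpent-4-en-1-yl]-4-oxocyclohexane-1-carbaldehyde | O=C[C@]1(C)CCC(=O)C[C@H]1CC[C@@H](C)C=C
F8 | step 3 | (1R,2R)-1-methyl-2-[(3R)-3-methylpent-4-en-1-yl]-4-oxocyclohexane-1-carboxylic acid | OC(=O)[C@]1(C)CCC(=O)C[C@H]1CC[C@@H](C)C=C
F9 | step 16 | (1S,5S,6R,8aS)-5-[(3S,4R)-4,5-diacetoxy-3-hydroxy-3-methylpentyl]-1,5,6-trimethyl-1,2,3,5,6,7,8,8a-octahydronaphthalene-1-carboxylic acid | CC(=O)O[C@H](COC(C)=O)[C@@](C)(O)CC[C@]1(C)C2=CCC[C@](C)(C(=O)O)[C@H]2CC[C@H]1C
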